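Numbering used throughout: the target carries the chromanone numbering O1, C2, C3, C4, C4a, C5, C6, C7, C8, C8a. Ring A is the carbocycle C4a–C8a, ring B the pyranone, and ring C the six-membered lactone that ties O7 to the acid in the intermediates. The bicyclic lactones 3–7 are named as chroman-2-ones; the hydroxyl that lies para to the benzylic-bearing carbon (O7 of the chroman-2-one) is the future O5, and the hydroxyl next to that carbon (O5 of the chroman-2-one) is the future O1. From 8 on, the fused-ring names use pyrano[2,3-f]chromene locants, in which O1–C6 coincide with the chromanone numbers, O7/C8/C9/C10 are the lactone ring and C10 is the benzylic carbon.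

## The problem

The target is a dearomatised acylphloroglucinol in which ring A, an enolised β-triketone (C5=O, C7=O, enol at C4), is fused to ring B, a cis-2,3-dimethyl dihydropyranone; C6 is quaternary and carries a prenyl group and a branched C10 chain joined through CH2, and C8 carries a 3-phenylpropanoic acid joined through its benzylic carbon. The five stereocentres fall into three mutually remote groups (the cis C2/C3 pair, the benzylic carbon on C8, and C6 with the chain methine two bonds away), and only within the C2/C3 pair can one centre direct the other, so the benzylic centre, C6 and the methine each need a reagent or catalyst of their own, the methine being at best a weak 1,3-guide for C6. Three features will not survive rough treatment: C3–H is α to the C4 carbonyl, so the cis pair slips to trans by enolisation or retro-oxa-Michael reaction; the C5–C6–C7 diketone cannot enolise at C6 and is open to retro-Claisen cleavage whenever it is not held as the delocalised anion; and three different alkenes (prenyl, 2-methylpropenyl, isopropenyl) exclude hydrogenation and strong protic or Lewis acids late in the route. The acid and the C7 oxygen are 1,5-related through C8 and the benzylic carbon and can therefore travel as an aryl lactone (ring C), which keeps ring A aromatic with a single free phenol at C5. In that aromatic form C6 is the only unsubstituted carbon of ring A and lies ortho to C5–OH, while in the target C6 carries CH2–CH(R)–CH=. The C5 oxygen, C6 and an exocyclic methylene are the atoms of an ortho-quinone methide, and the CH2–methine bond is the bond that an aldehyde α-carbon forms when it adds to that methylene; the aldehyde carbon is then held by the C5 oxygen as a lactol and later becomes the CH of the 2-methylpropenyl group. The task therefore reduces to four things: an enantioenriched tricyclic phenol, the quinone methide alkylation, one dearomatising C-prenylation that creates the quaternary centre, and the opening of ring C.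

## Retrosynthesis

**Ring C opened last (23 ⇒ 22).** The acyl–O7 bond is reconnected, so that the acid and the C7 oxygen of 23 become the enol lactone of 22. Carrying the acid as this lactone costs no protecting-group step, keeps the carboxylate out of every alkylation, and leaves only one oxygen (O5) free to direct chemistry at C6. The forward reaction is a saponification of the most electrophilic carbonyl in the molecule. It has to leave the cis C2/C3 pair and the quaternary diketone intact, which the delocalised triketone anion formed on opening should ensure.

**The quaternary carbon (22 ⇒ 20 + 21).** The C6–CH2 bond of the prenyl group is cut. The neighbouring cut, the branched chain at C6, would need an SN2 reaction of a hindered ring carbon with a β-branched primary electrophile that is itself chiral. A prenyl unit is the better electrophile and can be delivered through a π-allyl complex from prenyl acetate 21. The precursor 20 is an aromatic phenol with one stereocentre fewer. The forward reaction must choose carbon over oxygen, C6 over the ring-fusion carbon C8, the linear over the branched allyl terminus, and one face of C6. For the last point the substrate offers only the remote methine, so a chiral catalyst is needed.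

**The 2-methylpropenyl group (20 ⇒ 18).** The trisubstituted C=C is cut to a carbonyl, which in this molecule exists as lactol 18. Bringing the alkene in with the aldehyde instead would mean a β,γ-unsaturated aldehyde, which forms dienamines and loses its α-configuration. The precursor is three carbons smaller. The forward Wittig reaction must pass through the ring-opened aldehyde, present in the flask as its lithium phenoxide 19, without epimerising the α-carbon.

**The chain on C6 (18 ⇒ 11 + 14, the key disconnection).** Two bonds are cut: the CH2–CH bond of the side chain and the O5–C bond of the lactol. This cut uses the innate polarity of ring A: the phenol at C5 and a leaving group on the C6 methylene give quinone methide 16, and the aldehyde α-carbon of 14, as enamine 15, is the nucleophile. The alternatives are alkylation of an enolate by a C6 benzylic halide, which needs strong base next to an aryl lactone, or direct C6 alkylation of ring A by a chiral alkyl halide. Both are more demanding. The precursors are sulfone 11, which holds all ring stereocentres, and the achiral aldehyde 14. The forward reaction must set the methine under catalyst control and trap the hydroxy aldehyde 17 as lactol 18 before the α-centre can enolise.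

**The C6 methylene (11 ⇒ 9).** The C6–CH2 bond is cut to phenol 9, formaldehyde and sulfinate; the hydroxymethyl phenol 10 is the intermediate. C6 is the only free position of 9, so there is no regiochemical question. The forward reaction only has to stop at the monomeric sulfone.

**Ring B (9 ⇒ 8 ⇒ 7).** The methyl ether of 8 is the protected form of 9. In 8 the O1–C2 bond is cut to the o-hydroxyaryl tigloyl ketone 7. This closure makes both ring-B stereocentres in one catalytic step from an achiral side chain, and it is known to favour the cis isomer under cinchona catalysis. Compound 7 carries only the benzylic stereocentre. Ring B must close onto the oxygen next to the benzylic-bearing carbon and never onto the para oxygen, so the para oxygen is capped as a methyl ether. Methyl is the one ether that survives the preceding Friedel–Crafts step and can still be removed selectively, because in 8 it sits peri to the C4 carbonyl.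

**The tigloyl group (7 ⇒ 5 + 6).** The aryl–acyl bond is cut to phenol 5 and tigloyl chloride 6. The two unsubstituted positions of 5 are exchanged by moving the lactone from one oxygen flanking the benzylic-bearing carbon to the other (opening and reclosure). Acylation at either position therefore leads to the same hydrogen-bonded o-hydroxy ketone 7 once the lactone has equilibrated. Acylation ortho to the free hydroxyl gives 7 directly.

**Ring C and the benzylic centre (5 ⇒ 4 ⇒ 3 ⇒ 1 + 2).** Compound 5 is the mono-methyl ether of diol 4; in 4 the para hydroxyl is the only one that is never part of the lactone and is flanked by two ring hydrogens. Diol 4 comes from dimethyl ether 3, and in 3 the C4–phenyl bond is cut to 5,7-dimethoxycoumarin 1 and phenylboronic acid 2. The two methyl ethers of 1 cannot be told apart, so both are removed and one is put back. This detour is accepted because it lets the benzylic centre be set first, on a flat and robust coumarin, by a catalytic asymmetric conjugate addition.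

**The aldehyde (14 ⇒ 13 ⇒ 12).** The aldehyde is made by reducing ester 13, whose 1,1-disubstituted alkene comes from methylenation of the ketone of commercial ethyl 5-oxohexanoate 12.

## Roads not taken

**Alternative 1:** ring A is built from two non-aromatic pieces by cutting C7–C8 and C4a–C5.
- Forward key step: the pyranone acetate A3 is enolised under soft conditions and C-acylated at its methylene by the malonyl half-ester chloride A2. Base then drives C4a onto the methyl ester, closing ring A around the ready-made quaternary carbon to give the bicyclic trione ester A1.
- Merits: C6 is fixed in an open-chain compound before any ring exists. There is no dearomatisation, no competition between C- and O-alkylation and no aromatic regiochemistry. In this respect the road is better than the chosen one, which has to trust a catalyst-controlled prenylation or the separation of C6 epimers.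
- Weak points: the configuration of C6 in A2 rests only on the difference between an ester and an acid chloride on a carbon bearing two large, similar alkyl groups. Making that fully substituted malonate enantioselectively, together with the chain methine, is a research problem of its own. The ring closure attacks a neopentyl-type ester. The amine bases threaten the cis C3–H of the pyranone and the 1,3-diketone around the quaternary carbon. After the key step C8 still lacks the phenylpropanoic acid: the ester has to be removed and the triketone added to a cinnamic acid derivative with control of the benzylic centre by nothing nearer than C6.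
- Comparison: the centre that the chosen route sets first and most securely would here be set last and least securely. The chosen plan sets against the advantage at C6 three stereocentres made by precedented catalytic reactions on robust aromatic intermediates and a much shorter fragment synthesis.

**Alternative 2:** ring B is closed by cutting C3–C4.
- Forward key step: a chiral triazolium-derived carbene turns aldehyde A5 into its Breslow intermediate, which adds across the tethered vinyl group. This gives the bis(methoxymethyl) ether A4 with the C3 methyl created from the alkene terminus.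
- Merits: the precursor is a symmetrical phloroglucinaldehyde ether, so ring A poses no regiochemical question at that stage. C2 comes from an enantiopure allylic alcohol and C3 from a syn hydroacylation. The two protected oxygens of A4 are differentiated later by chelation for free, whereas the chosen route spends steps 2 and 3 on this.
- Weak points: carbene hydroacylation of an unactivated alkene needs heat and base, and the product has an enolisable C3–H, so the kinetic cis isomer forms under conditions that equilibrate it to trans. The doubly ortho-oxygenated aldehyde is hindered and electron-rich. A4 solves only ring B: the lactone ring with its benzylic centre would still have to be annulated at C8 in competition with C6, under acidic hydroarylation conditions that endanger cis C3 and give no control of the new centre.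
- Comparison: the chosen plan builds ring C first by an enantioselective conjugate addition, so the lactone differentiates the ring A positions before the sensitive chromanone exists. Alternative 2 is more elegant for ring B and weaker everywhere else.

**Alternative 3:** ring B is closed by cutting O1–C2.
- Forward key step: a cinchona alkaloid (quinine, or for this enantiomeric series more probably quinidine) catalyses the addition of the free phenol of the tigloyl ketone A7 to the enone. This gives the methoxymethyl-protected tricycle A6 with both ring-B stereocentres set as the cis pair.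
- Merits: the closure has close precedent on o-tigloylphenols, is catalytic, and gives the kinetic cis isomer under conditions too mild to equilibrate it.
- Weak points: as a strategy it is centred on the least demanding ring and is silent on C6, the chain methine and the quaternary centre. The methoxymethyl ether would not survive a Lewis-acid acylation on the way to A7 and needs acid for removal.
- Comparison: for ring B this road is as good as anything available, and the chosen route takes it over as its step 5. Compound 8 differs from A6 only in the ether group. It is not taken as the central idea because it ends where the real problem begins; the chosen plan adds the quinone methide alkylation and the dearomative prenylation.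

Key step: step 10

Assumption: the sense of induction of each chiral catalyst is taken from its closest analogy ((R)-SEGPHOS gives (R)-4-aryl lactones from coumarin; quinine gives (2R,3S)-cis chromanones from o-tigloylphenols, so quinidine is used here; the (S)-prolinol silyl ether gives R at the aldehyde α-carbon); the antipode or pseudo-enantiomer would be substituted if a sense proved opposite.

Assumption: 23 is written as the C4-enol tautomer of the β-triketone, and lactol 18 as a mixture of anomers that converge in step 11.

## Route

Step 1
Reactants: 1 5,7-dimethoxycoumarin (5,7-dimethoxy-2H-chromen-2-one); 2 phenylboronic acid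
Product: 3 (4R)-5,7-dimethoxy-4-phenylchroman-2-one
Conditions: Rh(acac)(C2H4)2 (3 mol%), (R)-SEGPHOS [(R)-5,5′-bis(diphenylphosphino)-4,4′-bi-1,3-benzodioxole] (3.3 mol%), PhB(OH)2 (5 equiv), dioxane/H2O 10:1, 60 °C
Reagents that add atoms: none
Why: Rhodium-catalysed asymmetric 1,4-addition of an arylboronic acid to a coumarin (Hayashi–Miyaura reaction): the phenylrhodium species formed by transmetalation inserts the C3=C4 bond on the face left open by the bisphosphine and the rhodium enolate is protonated by water; the new C4 stereocentre is set by the ligand.

Step 2
Reactants: 3 (4R)-5,7-dimethoxy-4-phenylchroman-2-one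
Product: 4 (4R)-5,7-dihydroxy-4-phenylchroman-2-one
Conditions: BBr3 (4 equiv), CH2Cl2, −78 °C → rt; aq. HCl work-up
Reagents that add atoms: none
Why: Lewis-acid cleavage of aryl methyl ethers by BBr3 (bromide attacks the methyl of the boron-bound ether); the lactone is untouched or re-closes on acidic work-up, reclosure on either flanking oxygen giving the same compound, and the benzylic stereocentre is not involved.

Step 3
Reactants: 4 (4R)-5,7-dihydroxy-4-phenylchroman-2-one
Product: 5 (4R)-5-hydroxy-7-methoxy-4-phenylchroman-2-one
Conditions: MeI (1.05 equiv), K2CO3 (1.1 equiv), acetone, 0 °C → rt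
Reagents that add atoms: iodomethane, CI
Why: Williamson etherification under substrate control: the hydroxyl para to the benzylic-bearing carbon is flanked by two ring hydrogens, whereas the other lies beside the carbon that carries the phenyl-substituted C4, so one equivalent of base and electrophile should cap the unhindered oxygen; over-methylated and regioisomeric material is separable.

Step 4
Reactants: 5 (4R)-5-hydroxy-7-methoxy-4-phenylchroman-2-one; 6 tigloyl chloride [(2E)-2-methylbut-2-enoyl chloride]
Product: 7 (4R)-5-hydroxy-7-methoxy-6-[(2E)-2-methylbut-2-enoyl]-4-phenylchroman-2-one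
Conditions: 6 (1.2 equiv), AlCl3 (3 equiv), CH2Cl2, 0 °C → rt; cold aq. HCl
Reagents that add atoms: none
Why: Friedel–Crafts acylation of the aluminium phenoxide, which delivers the acylium ortho to the free hydroxyl (directly or by O-acylation and Fries shift) and holds the product as an aluminium chelate, so that the enone stays uncyclised until work-up; the E geometry of 6 is retained and no stereocentre is formed.

Step 5
Reactants: 7 (4R)-5-hydroxy-7-methoxy-6-[(2E)-2-methylbut-2-enoyl]-4-phenylchroman-2-one
Product: 8 (2S,3R,10R)-5-methoxy-2,3-dimethyl-10-phenyl-2,3,9,10-tetrahydro-4H,8H-pyrano[2,3-f]chromene-4,8-dione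
Conditions: quinidine (20 mol%), chlorobenzene, 15 °C
Reagents that add atoms: none
Why: Cinchona-alkaloid-catalysed intramolecular oxa-Michael addition (6-endo-trig) of an o-hydroxyaryl tigloyl ketone: the quinuclidine nitrogen ion-pairs with the phenol while the alkaloid hydroxyl binds the enone, fixing the face of attack at the β-carbon (C2), and the enol is protonated within the same ion pair to give the kinetic cis C3; only the hydroxyl next to the benzylic-bearing carbon is free, so ring B can close in one direction only.

Step 6
Reactants: 8 (2S,3R,10R)-5-methoxy-2,3-dimethyl-10-phenyl-2,3,9,10-tetrahydro-4H,8H-pyrano[2,3-f]chromene-4,8-dione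
Product: 9 (2S,3R,10R)-5-hydroxy-2,3-dimethyl-10-phenyl-2,3,9,10-tetrahydro-4H,8H-pyrano[2,3-f]chromene-4,8-dione
Conditions: BCl3 (2 equiv), CH2Cl2, −78 → 0 °C; then H2O
Reagents that add atoms: none
Why: Chelation-assisted demethylation: BCl3 bridges the C4 carbonyl and the peri methoxy oxygen and chloride removes the methyl by SN2; the base-free, low-temperature conditions leave the lactone and the epimerisable cis C3 centre alone.

Step 7
Reactants: 9 (2S,3R,10R)-5-hydroxy-2,3-dimethyl-10-phenyl-2,3,9,10-tetrahydro-4H,8H-pyrano[2,3-f]chromene-4,8-dione
Product: 11 (2S,3R,10R)-5-hydroxy-2,3-dimethyl-6-[(4-methylbenzenesulfonyl)methyl]-10-phenyl-2,3,9,10-tetrahydro-4H,8H-pyrano[2,3-f]chromene-4,8-dione, via hydroxymethyl phenol 10 (not isolated)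
Conditions: (CH2O)n (1.5 equiv), sodium p-toluenesulfinate (3 equiv), HCO2H/H2O 1:1, rt → 40 °C
Reagents that add atoms: formaldehyde (as paraformaldehyde), C=O; sodium p-toluenesulfinate, Cc1ccc(cc1)S(=O)[O-].[Na+]
Why: Mannich-type three-component sulfonylmethylation: electrophilic hydroxymethylation at C6, the only unsubstituted position of ring A, gives 10, whose benzylic hydroxyl is replaced under acid by the sulfur of the sulfinate; the excess of sulfinate outcompetes a second phenol for the benzylic cation.

Step 8
Reactants: 12 ethyl 5-oxohexanoate
Product: 13 ethyl 5-methylhex-5-enoate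
Conditions: Ph3PCH3Br (1.2 equiv), KOtBu (1.15 equiv), THF, 0 °C → rt
Reagents that add atoms: methyltriphenylphosphonium bromide, C[P+](c1ccccc1)(c1ccccc1)c1ccccc1.[Br-]
Why: Wittig methylenation; the non-stabilised ylide attacks the ketone much faster than the ethyl ester.

Step 9
Reactants: 13 ethyl 5-methylhex-5-enoate
Product: 14 5-methylhex-5-enal
Conditions: i-Bu2AlH (1.05 equiv), CH2Cl2, −78 °C; aq. KNaC4H4O6 (potassium sodium tartrate)
Reagents that add atoms: none
Why: Partial reduction of an ester by i-Bu2AlH at −78 °C, where the tetrahedral aluminium hemiacetal persists until hydrolysis and so stops at the aldehyde.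

Step 10
Reactants: 11 (2S,3R,10R)-5-hydroxy-2,3-dimethyl-6-[(4-methylbenzenesulfonyl)methyl]-10-phenyl-2,3,9,10-tetrahydro-4H,8H-pyrano[2,3-f]chromene-4,8-dione; 14 5-methylhex-5-enal
Product: 18 lactol (cyclic hemiacetal between O5 and the aldehyde carbon; the carbon bearing the 3-methylbut-3-en-1-yl group is R; both anomers), via enamine 15 (not isolated), via quinone methide 16 (not isolated), via hydroxy aldehyde 17 (not isolated)
Conditions: 14 (2.5 equiv), (S)-2-[diphenyl(trimethylsilyloxy)methyl]pyrrolidine (20 mol%), NaHCO3 (sat. aq.), CH2Cl2, 0 °C → rt
Reagents that add atoms: none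
Why: Enamine-catalysed α-alkylation of an aldehyde by an ortho-quinone methide generated in situ from a 2-(sulfonylmethyl)phenol, a known route to chroman-2-ols. Bicarbonate deprotonates the C5 phenol of 11 and sulfinate leaves by 1,4-elimination to give 16, whose exocyclic methylene on C6 is the only electrophilic carbon of its kind because C6 was the single free position of ring A. Aldehyde 14 condenses with the pyrrolidine catalyst to the E-enamine 15, whose α-carbon adds to the methylene of 16 (stepwise Michael addition or its concerted [4+2] equivalent), forming the CH2–CH bond and restoring the aromaticity of ring A. Hydrolysis of the iminium ion returns the catalyst and gives 17, whose C5 hydroxyl closes onto the aldehyde by 6-exo-trig hemiacetalisation to the lactol ring of 18. The one new stereocentre that matters, the chain methine, is set by the catalyst: the diphenyl(silyloxy)methyl group covers one face of 15 and the quinone methide adds to the other, which for the (S)-catalyst corresponds to R at this carbon, the same sense as in its additions to nitroalkenes; the stereocentres of 11 are too remote to interfere. The lactol carbon forms as both anomers, which is of no consequence because it becomes an sp2 carbon in step 11. The step needs chemoselectivity for the enamine over water, sulfinate and a second quinone methide, served by releasing 16 slowly with a weak base in the presence of excess 14, and it needs the α-stereocentre to survive, which the immediate lactol closure secures by removing the enolisable aldehyde.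

Step 11
Reactants: 18 lactol (cyclic hemiacetal between O5 and the aldehyde carbon; both anomers)
Product: 20 (2S,3R,10R)-5-hydroxy-2,3-dimethyl-6-[(2R)-5-methyl-2-(2-methylprop-1-en-1-yl)hex-5-en-1-yl]-10-phenyl-2,3,9,10-tetrahydro-4H,8H-pyrano[2,3-f]chromene-4,8-dione, via lithium phenoxide 19 (not isolated)
Conditions: i-PrPPh3I (2.6 equiv), n-BuLi (2.5 equiv), THF, 0 °C; then 18, −78 → 0 °C; aq. NH4Cl
Reagents that add atoms: isopropyltriphenylphosphonium iodide, CC(C)[P+](c1ccccc1)(c1ccccc1)c1ccccc1.[I-]
Why: Wittig olefination of a lactol through its open form: the first equivalent of ylide deprotonates the hemiacetal hydroxyl of 18, which opens to the aldehyde lithium phenoxide 19 (a chelated o-acylphenoxide is a good leaving group), and the second equivalent converts the aldehyde of 19 into the trisubstituted alkene, the phenol being restored on NH4Cl work-up; as a phenoxide the molecule resists enolisation at C3, and the low temperature keeps the hindered ylide away from the aryl lactone and the α-proton of the aldehyde, so the methine configuration is carried over.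

Step 12
Reactants: 20 (2S,3R,10R)-5-hydroxy-2,3-dimethyl-6-[(2R)-5-methyl-2-(2-methylprop-1-en-1-yl)hex-5-en-1-yl]-10-phenyl-2,3,9,10-tetrahydro-4H,8H-pyrano[2,3-f]chromene-4,8-dione; 21 prenyl acetate (3-methylbut-2-en-1-yl acetate)
Product: 22 (2S,3R,6S,10R)-2,3-dimethyl-6-(3-methylbut-2-en-1-yl)-6-[(2R)-5-methyl-2-(2-methylprop-1-en-1-yl)hex-5-en-1-yl]-10-phenyl-2,3,9,10-tetrahydro-4H-pyrano[2,3-f]chromene-4,5,8(6H)-trione
Conditions: 21 (1.5 equiv), Pd2(dba)3·CHCl3 (2.5 mol%), N,N′-[(1R,2R)-cyclohexane-1,2-diyl]bis[2-(diphenylphosphino)benzamide] (7.5 mol%), Cs2CO3 (1.2 equiv), toluene, 0 °C → rt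
Reagents that add atoms: none
Why: Proposed new method: catalyst-controlled dearomative C-prenylation of a 2-acyl-6-alkylphenoxide; the phenoxide of 20 is expected to attack the unsubstituted terminus of the cationic π-prenyl complex formed from 21 and zerovalent palladium through C6, the ortho carbon that carries the charge of the vinylogous-acid anion and is less hindered than the ring-fusion carbon C8, while O-prenylation should be reversible because an o-acylphenoxide is a good leaving group, so that the C–C bonded dienone is the sink; the chiral diamide–diphosphine pocket is asked to choose the face of C6 (the ligand antipode is used if the 6R epimer results), the substrate offering only the remote chain methine; the closest known reaction types are the palladium-catalysed asymmetric allylic dearomatisation of naphthols and phenols with such ligands and the base-mediated dearomative prenylation of acylphloroglucinols.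

Step 13
Reactants: 22 (2S,3R,6S,10R)-2,3-dimethyl-6-(3-methylbut-2-en-1-yl)-6-[(2R)-5-methyl-2-(2-methylprop-1-en-1-yl)hex-5-en-1-yl]-10-phenyl-2,3,9,10-tetrahydro-4H-pyrano[2,3-f]chromene-4,5,8(6H)-trione
Product: 23 (3R)-3-[(2S,3R,6S)-4-hydroxy-2,3-dimethyl-6-(3-methylbut-2-en-1-yl)-6-[(2R)-5-methyl-2-(2-methylprop-1-en-1-yl)hex-5-en-1-yl]-5,7-dioxo-3,5,6,7-tetrahydro-2H-chromen-8-yl]-3-phenylpropanoic acid (CNP0155375.3)
Conditions: LiOH (3 equiv), THF/H2O 3:1, 0 °C; then 1 M HCl to pH 3
Reagents that add atoms: water (delivered as aqueous LiOH), O
Why: Saponification of the enol lactone, an acylated vinylogous acid and therefore the most electrophilic carbonyl present; the C7 oxygen is released as part of the delocalised triketone enolate, which protects C3–H and the C5–C6–C7 unit against epimerisation and retro-Claisen cleavage, and acidification gives 23 as its enol tautomer with all five stereocentres untouched.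

## Compound list

1 | 5,7-dimethoxycoumarin | COc1cc(OC)c2C=CC(=O)Oc2c1 | starting material
2 | phenylboronic acid | OB(O)c1ccccc1 | starting material
3 | (4R)-5,7-dimethoxy-4-phenylchroman-2-one | COc1cc(OC)c2[C@@H](c3ccccc3)CC(=O)Oc2c1 | intermediate
4 | (4R)-5,7-dihydroxy-4-phenylchroman-2-one | Oc1cc(O)c2[C@@H](c3ccccc3)CC(=O)Oc2c1 | intermediate
5 | (4R)-5-hydroxy-7-methoxy-4-phenylchroman-2-one | COc1cc(O)c2[C@@H](c3ccccc3)CC(=O)Oc2c1 | intermediate
6 | tigloyl chloride, (2E)-2-methylbut-2-enoyl chloride | C/C=C(\C)C(=O)Cl | starting material
7 | (4R)-5-hydroxy-7-methoxy-6-[(2E)-2-methylbut-2-enoyl]-4-phenylchroman-2-one | C/C=C(\C)C(=O)c1c(O)c2[C@@H](c3ccccc3)CC(=O)Oc2cc1OC | intermediate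
8 | (2S,3R,10R)-5-methoxy-2,3-dimethyl-10-phenyl-2,3,9,10-tetrahydro-4H,8H-pyrano[2,3-f]chromene-4,8-dione | COc1cc2OC(=O)C[C@H](c3ccccc3)c2c2O[C@@H](C)[C@@H](C)C(=O)c12 | intermediate
9 | (2S,3R,10R)-5-hydroxy-2,3-dimethyl-10-phenyl-2,3,9,10-tetrahydro-4H,8H-pyrano[2,3-f]chromene-4,8-dione | Oc1cc2OC(=O)C[C@H](c3ccccc3)c2c2O[C@@H](C)[C@@H](C)C(=O)c12 | intermediate
10 | (2S,3R,10R)-5-hydroxy-6-(hydroxymethyl)-2,3-dimethyl-10-phenyl-2,3,9,10-tetrahydro-4H,8H-pyrano[2,3-f]chromene-4,8-dione | OCc1c(O)c2C(=O)[C@H](C)[C@H](C)Oc2c2[C@@H](c3ccccc3)CC(=O)Oc12 | intermediate (not isolated)
11 | (2S,3R,10R)-5-hydroxy-2,3-dimethyl-6-[(4-methylbenzenesulfonyl)methyl]-10-phenyl-2,3,9,10-tetrahydro-4H,8H-pyrano[2,3-f]chromene-4,8-dione | Cc1ccc(cc1)S(=O)(=O)Cc1c(O)c2C(=O)[C@H](C)[C@H](C)Oc2c2[C@@H](c3ccccc3)CC(=O)Oc12 | intermediate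
12 | ethyl 5-oxohexanoate | CCOC(=O)CCCC(C)=O | starting material
13 | ethyl 5-methylhex-5-enoate | CCOC(=O)CCCC(C)=C | intermediate
14 | 5-methylhex-5-enal | C=C(C)CCCC=O | intermediate
15 | (2S)-2-[diphenyl(trimethylsilyloxy)methyl]-1-[(1E)-5-methylhexa-1,5-dien-1-yl]pyrrolidine (enamine of 14) | C=C(C)CC/C=C/N1CCC[C@H]1C(O[Si](C)(C)C)(c1ccccc1)c1ccccc1 | intermediate (not isolated)
16 | (2S,3R,10R)-2,3-dimethyl-6-methylidene-10-phenyl-2,3,9,10-tetrahydro-4H-pyrano[2,3-f]chromene-4,5,8(6H)-trione (ortho-quinone methide) | C=C1C(=O)C2=C(O[C@@H](C)[C@@H](C)C2=O)C2=C1OC(=O)C[C@@H]2c1ccccc1 | intermediate (not isolated)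
17 | (2R)-2-{[(2S,3R,10R)-5-hydroxy-2,3-dimethyl-4,8-dioxo-10-phenyl-2,3,9,10-tetrahydro-4H,8H-pyrano[2,3-f]chromen-6-yl]methyl}-5-methylhex-5-enal | C=C(C)CC[C@@H](C=O)Cc1c(O)c2C(=O)[C@H](C)[C@H](C)Oc2c2[C@@H](c3ccccc3)CC(=O)Oc12 | intermediate (not isolated)
18 | lactol: cyclic hemiacetal of 17 between O5 and the aldehyde carbon; the new 2-hydroxy-3-(3-methylbut-3-en-1-yl)dihydropyran ring is fused at O5/C6, the butenyl-bearing carbon is R, both anomers | C=C(C)CC[C@@H]1Cc2c(OC1O)c1C(=O)[C@H](C)[C@H](C)Oc1c1[C@@H](c3ccccc3)CC(=O)Oc21 | intermediate
19 | lithium (2S,3R,10R)-6-[(2R)-2-formyl-5-methylhex-5-en-1-yl]-2,3-dimethyl-4,8-dioxo-10-phenyl-2,3,9,10-tetrahydro-4H,8H-pyrano[2,3-f]chromen-5-olate (ring-opened form of 18 as its lithium phenoxide) | C=C(C)CC[C@@H](C=O)Cc1c([O-])c2C(=O)[C@H](C)[C@H](C)Oc2c2[C@@H](c3ccccc3)CC(=O)Oc12.[Li+] | intermediate (not isolated)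
20 | (2S,3R,10R)-5-hydroxy-2,3-dimethyl-6-[(2R)-5-methyl-2-(2-methylprop-1-en-1-yl)hex-5-en-1-yl]-10-phenyl-2,3,9,10-tetrahydro-4H,8H-pyrano[2,3-f]chromene-4,8-dione | C=C(C)CC[C@@H](C=C(C)C)Cc1c(O)c2C(=O)[C@H](C)[C@H](C)Oc2c2[C@@H](c3ccccc3)CC(=O)Oc12 | intermediate
21 | prenyl acetate, 3-methylbut-2-en-1-yl acetate | CC(C)=CCOC(C)=O | starting material
22 | (2S,3R,6S,10R)-2,3-dimethyl-6-(3-methylbut-2-en-1-yl)-6-[(2R)-5-methyl-2-(2-methylprop-1-en-1-yl)hex-5-en-1-yl]-10-phenyl-2,3,9,10-tetrahydro-4H-pyrano[2,3-f]chromene-4,5,8(6H)-trione | C=C(C)CC[C@@H](C=C(C)C)C[C@@]1(CC=C(C)C)C(=O)C2=C(O[C@@H](C)[C@@H](C)C2=O)C2=C1OC(=O)C[C@@H]2c1ccccc1 | intermediate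
23 | (3R)-3-[(2S,3R,6S)-4-hydroxy-2,3-dimethyl-6-(3-methylbut-2-en-1-yl)-6-[(2R)-5-methyl-2-(2-methylprop-1-en-1-yl)hex-5-en-1-yl]-5,7-dioxo-3,5,6,7-tetrahydro-2H-chromen-8-yl]-3-phenylpropanoic acid | C=C(C)CC[C@@H](C=C(C)C)C[C@@]1(CC=C(C)C)C(=O)C2=C(O)[C@H](C)[C@H](C)OC2=C([C@H](CC(=O)O)c2ccccc2)C1=O | target

## Step count and least certain steps

Total: 13 steps. Longest linear sequence: 11 steps (steps 1–7 and 10–13); steps 8–9 are a two-step branch that supplies 14.

**Step 12 (bears the label "Proposed new method:").**
- What may go wrong: poor facial selectivity at C6, because no close precedent shows that a chiral palladium pocket can discriminate the faces of this hexasubstituted phenoxide; O-prenylation that does not revert; attack at the substituted allyl terminus; or attack through C8.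
- Fallback, using known chemistry only: it sets out from 20. The lactone is saponified with aqueous KOH to the tri-anion of the seco acid F1, generated and used in situ; it now has oxido groups on both sides of C6, the classical acylphloroglucinol arrangement. Prenyl bromide is added to the cold alkaline solution. This is the long-established base-mediated dearomative C-alkylation of acylphloroglucinols, in which the carbon between two oxido groups reacts and water disfavours O-alkylation; any prenyl ester of the carboxylate is cleaved by the excess hydroxide. Without catalyst control the reaction should give 23 together with its C6 epimer F2. They are diastereomers and are separated by preparative HPLC. The fallback rejoins the route at 23 and also replaces step 13.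

**Step 10 (key step).**
- What may go wrong: the unsubstituted, acyl-activated quinone methide may oligomerise or be re-captured by sulfinate and water faster than the enamine reaches it; the secondary amine catalyst may be acylated by the aryl lactone and so be consumed; or face selectivity on the enamine may be modest.
- Fallback: it sets out from 11 and 14 and keeps the same bonds but replaces enamine catalysis by an auxiliary-controlled cycloaddition. Aldehyde 14 is converted with (1R,2S)-2-phenylcyclohexanol (acid catalysis, removal of water) into the acetal F3. Elimination of one equivalent of the alcohol with Me3SiOTf and i-Pr2NEt gives the chiral Z-enol ether F4. Quinone methide 16 is released from 11 with a mild base in the presence of F4 and is trapped in an inverse-electron-demand [4+2] cycloaddition, a reaction known to be diastereoselective with such enol ethers, giving the 2-alkoxychroman acetal F5. Mild aqueous acid hydrolyses F5 to lactol 18, where the route is rejoined. The antipode of the auxiliary is used if the methine forms as S.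

**Step 11.**
- What may go wrong: acylation of the ylide by the aryl lactone; enolisation of the α-branched aldehyde with loss of the methine configuration; or base-induced epimerisation at C3, all because a strongly basic, nucleophilic reagent meets an ester and two enolisable centres.
- Fallback: it sets out from 18 and avoids basic ylides. Dibromo-olefination with CBr4 and PPh3 (Ramirez reaction, neutral conditions) gives the 1,1-dibromoalkene F6. Both bromides are then replaced by methyl in a palladium-catalysed Negishi coupling (Me2Zn, Pd(t-Bu3P)2, THF), which tolerates the lactone and the ketone. This gives 20, where the route is rejoined.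

**Step 1.**
- What may go wrong: slow insertion of the coumarin into the phenylrhodium bond, because the peri methoxy group at C5 crowds C4, so that protodeboronation of 2 takes over; or lower enantioselectivity than with the parent coumarin.
- Fallback: it does not set out from 1 and 2 but from commercial phloroglucinol and (E)-cinnamic acid, and replaces steps 1 and 2. Acid-mediated hydroarylation and lactonisation (CF3CO2H, 70 °C) gives the racemic diol F7 in one step. Its enantiomers are separated by preparative chromatography on a chiral stationary phase, and the (R)-enantiomer is 4, where the route is rejoined.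

**Step 7.**
- What may go wrong: capture of the benzylic cation by a second molecule of 9 (methylene-bridged dimer) instead of sulfinate, or acid-promoted epimerisation at C3 on prolonged warming.
- Fallback: it sets out from 9 and separates C–C bond formation from sulfone formation. Aminomethylation with [CH2=NMe2]I in CH2Cl2 gives the Mannich base F8, which cannot dimerise. Heating F8 with sodium p-toluenesulfinate in acetic acid exchanges the amine for the sulfinate by elimination and re-addition. This gives 11, where the route is rejoined.

## Further compounds

F1 | step 12 | (3R)-3-{(2S,3R)-5,7-dihydroxy-2,3-dimethyl-6-[(2R)-5-methyl-2-(2-methylprop-1-en-1-yl)hex-5-en-1-yl]-4-oxochroman-8-yl}-3-phenylpropanoic acid (seco acid, used as its tri-anion) | C=C(C)CC[C@@H](C=C(C)C)Cc1c(O)c2C(=O)[C@H](C)[C@H](C)Oc2c([C@H](CC(=O)O)c2ccccc2)c1O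
F2 | step 12 | C6 epimer of 23, (6R) | C=C(C)CC[C@@H](C=C(C)C)C[C@]1(CC=C(C)C)C(=O)C2=C(O)[C@H](C)[C@H](C)OC2=C([C@H](CC(=O)O)c2ccccc2)C1=O
F3 | step 10 | 5-methyl-1,1-bis{[(1R,2S)-2-phenylcyclohexyl]oxy}hex-5-ene (acetal of 14) | C=C(C)CCCC(O[C@@H]1CCCC[C@H]1c1ccccc1)O[C@@H]1CCCC[C@H]1c1ccccc1
F4 | step 10 | [(1S,2R)-2-{[(1Z)-5-methylhexa-1,5-dien-1-yl]oxy}cyclohexyl]benzene (enol ether of 14 with (1R,2S)-2-phenylcyclohexanol) | C=C(C)CC/C=C\O[C@@H]1CCCC[C@H]1c1ccccc1
F5 | step 10 | O-[(1R,2S)-2-phenylcyclohexyl] acetal of lactol 18 (2-alkoxychroman cycloadduct, butenyl-bearing carbon R) | C=C(C)CC[C@@H]1Cc2c(OC1O[C@@H]4CCCC[C@H]4c5ccccc5)c1C(=O)[C@H](C)[C@H](C)Oc1c1[C@@H](c3ccccc3)CC(=O)Oc21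
F6 | step 11 | (2S,3R,10R)-6-[(2R)-2-(2,2-dibromoethenyl)-5-methylhex-5-en-1-yl]-5-hydroxy-2,3-dimethyl-10-phenyl-2,3,9,10-tetrahydro-4H,8H-pyrano[2,3-f]chromene-4,8-dione | C=C(C)CC[C@@H](C=C(Br)Br)Cc1c(O)c2C(=O)[C@H](C)[C@H](C)Oc2c2[C@@H](c3ccccc3)CC(=O)Oc12
F7 | step 1 | racemic 5,7-dihydroxy-4-phenylchroman-2-one | Oc1cc(O)c2C(c3ccccc3)CC(=O)Oc2c1
F8 | step 7 | (2S,3R,10R)-6-[(dimethylamino)methyl]-5-hydroxy-2,3-dimethyl-10-phenyl-2,3,9,10-tetrahydro-4H,8H-pyrano[2,3-f]chromene-4,8-dione | CN(C)Cc1c(O)c2C(=O)[C@H](C)[C@H](C)Oc2c2[C@@H](c3ccccc3)CC(=O)Oc12
A1 | alternative 1 | 2-(trimethylsilyl)ethyl (2S,3R,6R)-4-hydroxy-2,3-dimethyl-6-(3-methylbut-2-en-1-yl)-6-[(2R)-5-methyl-2-(2-methylprop-1-en-1-yl)hex-5-en-1-yl]-5,7-dioxo-3,5,6,7-tetrahydro-2H-chromene-8-carboxylate (C6 arranged in space as in 23) | C=C(C)CC[C@@H](C=C(C)C)C[C@@]1(CC=C(C)C)C(=O)C2=C(O)[C@H](C)[C@H](C)OC2=C(C(=O)OCC[Si](C)(C)C)C1=O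
A2 | alternative 1 | methyl (2R)-2-(chlorocarbonyl)-5-methyl-2-[(2R)-5-methyl-2-(2-methylprop-1-en-1-yl)hex-5-en-1-yl]hex-4-enoate | C=C(C)CC[C@@H](C=C(C)C)C[C@@](C(=O)Cl)(CC=C(C)C)C(=O)OC
A3 | alternative 1 | 2-(trimethylsilyl)ethyl 2-[(2S,3R)-2,3-dimethyl-4-oxo-3,4-dihydro-2H-pyran-6-yl]acetate | C[C@@H]1OC(CC(=O)OCC[Si](C)(C)C)=CC(=O)[C@@H]1C
A4 | alternative 2 | (2S,3R)-5,7-bis(methoxymethoxy)-2,3-dimethylchroman-4-one | COCOc1cc(OCOC)c2C(=O)[C@H](C)[C@H](C)Oc2c1
A5 | alternative 2 | 2-{[(2S)-but-3-en-2-yl]oxy}-4,6-bis(methoxymethoxy)benzaldehyde | COCOc1cc(OCOC)c(C=O)c(O[C@@H](C)C=C)c1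
A6 | alternative 3 | (2S,3R,10R)-5-(methoxymethoxy)-2,3-dimethyl-10-phenyl-2,3,9,10-tetrahydro-4H,8H-pyrano[2,3-f]chromene-4,8-dione | COCOc1cc2OC(=O)C[C@H](c3ccccc3)c2c2O[C@@H](C)[C@@H](C)C(=O)c12
A7 | alternative 3 | (4R)-5-hydroxy-7-(methoxymethoxy)-6-[(2E)-2-methylbut-2-enoyl]-4-phenylchroman-2-one | COCOc1cc2OC(=O)C[C@H](c3ccccc3)c2c(O)c1C(=O)/C(C)=C/C
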